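Thursday's flask runs longer than Saturday's (10 d against 3.0 d) on the same charge, so the two can differ in the share of monomer converted and in the chains begun.

all flasks: free monomer 0.30 M

|  | initiator | remark | time |
|---|---|---|---|
| south | 2.1 mM | run made earlier |  |
| north-east | 3.3 mM | run made earlier |  |
| Thursday's | 1.5 mM |  | 10 d |
| Saturday's | 1.5 mM |  | 3.0 d |

| run | time / d | monomer in chains / % | free monomer / % |
|---|---|---|---|
| south | 1.67 | 21.9 | 78.6 |
| south | 3.00 | 49.2 | 50.4 |
| south | 5.00 | 77.5 | 22.2 |
| south | 6.00 | 84.5 | 14.1 |
| south | 8.00 | 93.2 | 4.7 |
| north-east | 1.67 | 30.8 | 68.5 |
| north-east | 3.00 | 62.9 | 36.3 |
| north-east | 5.00 | 88.7 | 10.5 |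
| north-east | 6.00 | 93.5 | 6.0 |
| north-east | 8.00 | 97.5 | 1.5 |

(standard deviation of a reading: 0.5 percentage points)

* which of the two ends with the longer chains by the average number of monomer units in a chain (chains begun, living or dead) ("neither" if they lie within 10%) (Thursday's / Saturday's / neither)
* average number of monomer units in a chain (chains begun, living or dead) at the end, Thursday's
* average number of monomer units in a chain (chains begun, living or dead) at the end, Saturday's

- the average divides the monomer in chains by the number of chains begun, living and dead together
- the earlier runs do not show the number of chains; that part of a forecast is a guess

1. The charge ratio (target degree of polymerisation), free monomer charged over initiator charged, is 200. The average length equals this ratio times the share of free monomer in chains, divided by the share of initiator that has begun a chain. The readings show the first share but not the second, so my bracket takes one chain per charged initiator.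

2. Bound from above: with the free monomer wholly in chains, Thursday's length under that assumption equals the charge ratio, 200.

3. Bound from below: in the south run, ln(M0/M) reads 3.06 at 8.00 d. The north-east run stands 1.37 times higher on 1.57 times the initiator, so scaling down in proportion to initiator is cautious. For Thursday's this gives 2.18 at that time.

4. Tightening: the south run's last slope, 0.549 d⁻¹, scaled the same way over the remaining 2.00 d, raises the logarithm to 2.97. That means 94.9% of the free monomer used up. The south run's last readings put 97.8% of the free monomer used up into chains, so Thursday's has about 92.8% in chains, and the bracket has a low end of 186.

5. For Saturday's, the same scaling at 3.00 d, with the south run's share in chains at that reading, gives 76.8 on one chain per charged initiator. My reckoning therefore favours Thursday's.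

6. The forecast names Thursday's, with 192 inside the bracket  and 110 for Saturday's, above my figure. Its ground for the count: “Chain count is assumed, with full initiator efficiency; lower efficiency lengthens both.”

7. The flasks give Thursday's as the longer, at 297 against 170. Thursday's stands above the bracket.

    free monomer + initiator → living end + monomer in chains (k = 9.20 × 10⁻⁶ M⁻¹ s⁻¹)
    free monomer + living end → monomer in chains + living end, rate k2*[living end]*[free monomer] (k = 0.00470 M⁻¹ s⁻¹)
    free monomer → decomposition product (k = 3.20 × 10⁻⁸ s⁻¹)

In Saturday's flask at 3.00 d, free monomer has a half-life of 2.5 d by propagation, shorter than the 4.8 d of initiator by chain starting. Saturday's ends with 55% of its initiator unbound, and Thursday's ends with 37% while its free monomer stands at 5.0%. Thursday's charge ratio, times 93.8% in chains, over the 63.0% of initiator used, gives 298. A further flask, Saturday's recipe with 1.2 M of free monomer, has a charge ratio of 800, 67.7% in chains and 15% of its initiator left, and its average length is 636.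

The data are calculated from invented constants.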